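**Retrosynthetic overview**

1. Rings: A = phloroglucinol ring, B = dihydropyran, C = cyclopentane, D = cyclohexene spiro-linked to C. The last operations are the two formyl groups (Rieche formylation), O-demethylation, and the ring-D methyl stereocentre from a ring-D ketone (Wittig, then face-selective hydrogenation).
2. Key disconnection: the bond from the spiro carbon to the vinylic CH of ring D, made by palladium-catalysed intramolecular α-alkenylation of a ketone enolate with an alkenyl iodide. This closes ring D with its double bond in place and sets the quaternary spiro centre stereoconvergently.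
3. Enabling feature: in ring D the spiro carbon lies between the vinylic CH and the methyl-bearing carbon. Carried as C=O, that carbon makes the spiro carbon (a ring-C carbon next to the O-bearing B/C fusion carbon) an enolisable α-carbon, and the cis-fused B/C bicycle shields its concave face.
4. The ketone comes from a lactol by aldol condensation (ring C) and oxa-Michael re-closure (ring B). The lactol comes from (4R)-4-isobutyl-5,7-dimethoxydihydrocoumarin (asymmetric conjugate addition, then two enolate alkylations anti to isobutyl).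
5. Ring order: A (bought, in the coumarin) → B → C (B opened and re-closed cis) → D (key step).

Key step: step 10

Remark: Grignard reagents and LiN(i-Pr)2 are used as commercial solutions, aqueous work-ups are written as quenching with water, and the hand of the ferrocenyl diphosphine in step 4 is taken as the one that gives the 4R lactone.

**Step 1**
Reactants: 1 2-(3-chloropropyl)-2-methyl-1,3-dioxolane
Product: 2 2-(3-iodopropyl)-2-methyl-1,3-dioxolane
Conditions: NaI, acetone, reflux
Reagents that add atoms: sodium iodide, [Na+].[I-]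
Why: Finkelstein halide exchange (SN2) driven by precipitation of NaCl should give the more reactive primary iodide without touching the ketal.

**Step 2**
Reactants: 3 prop-2-yn-1-ol; 4 isopropylmagnesium chloride
Product: 6 (2Z)-3-iodo-2-(propan-2-yl)prop-2-en-1-ol, via alkenylmagnesium alkoxide 5 (not isolated)
Conditions: i-PrMgCl (3 equiv), CuI (10 mol %), Et2O/THF, −10 °C to 23 °C; then I2, THF, −78 °C to 0 °C; H2O
Reagents that add atoms: iodine, [I][I]
Why: Copper-catalysed anti-carbomagnesiation of the propargylic alkoxide should place isopropyl on the internal carbon and magnesium on the terminal carbon inside a five-membered magnesium alkoxide chelate, so that iodinolysis with retention gives the alkenyl iodide with iodine cis to CH2OH.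

**Step 3**
Reactants: 6 (2Z)-3-iodo-2-(propan-2-yl)prop-2-en-1-ol
Product: 7 (1Z)-3-bromo-1-iodo-2-(propan-2-yl)prop-1-ene
Conditions: CBr4, PPh3, CH2Cl2, 0 °C
Reagents that add atoms: carbon tetrabromide, BrC(Br)(Br)Br
Why: Appel bromination of the primary allylic alcohol (SN2 on the oxyphosphonium ion) should leave the alkenyl iodide and the double-bond geometry untouched.

**Step 4**
Reactants: 8 5,7-dimethoxy-2H-chromen-2-one; 9 isobutylmagnesium bromide
Product: 10 (4R)-5,7-dimethoxy-4-(2-methylpropyl)-3,4-dihydro-2H-chromen-2-one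
Conditions: CuBr·SMe2 (5 mol %), (R)-1-[(S)-2-(diphenylphosphino)ferrocenyl]ethyldicyclohexylphosphine (6 mol %), t-BuOMe, −78 °C; then H2O
Reagents that add atoms: none
Why: Copper-catalysed asymmetric conjugate addition of a Grignard reagent to a coumarin should set the benzylic stereocentre (4R) by enantioface selection at C-4 within the chiral diphosphine–copper complex, with 1,2-addition suppressed at −78 °C.

**Step 5**
Reactants: 10 (4R)-5,7-dimethoxy-4-(2-methylpropyl)-3,4-dihydro-2H-chromen-2-one; 2 2-(3-iodopropyl)-2-methyl-1,3-dioxolane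
Product: 12 (3R,4R)-5,7-dimethoxy-3-[3-(2-methyl-1,3-dioxolan-2-yl)propyl]-4-(2-methylpropyl)-3,4-dihydro-2H-chromen-2-one, via lithium enolate 11 (not isolated)
Conditions: LiN(i-Pr)2 (1.1 equiv), THF, −78 °C; then 2, DMPU, −78 °C to −30 °C
Reagents that add atoms: none
Why: SN2 alkylation of the dihydrocoumarin lithium enolate should occur anti to the pseudo-axial 4-isobutyl group (3,4-trans), a C-3 configuration that is erased again in step 6.

**Step 6**
Reactants: 12 (3R,4R)-5,7-dimethoxy-3-[3-(2-methyl-1,3-dioxolan-2-yl)propyl]-4-(2-methylpropyl)-3,4-dihydro-2H-chromen-2-one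
Product: 14 (3S,4S)-5,7-dimethoxy-3-methyl-3-[3-(2-methyl-1,3-dioxolan-2-yl)propyl]-4-(2-methylpropyl)-3,4-dihydro-2H-chromen-2-one, via lithium enolate 13 (not isolated)
Conditions: LiN(i-Pr)2 (1.2 equiv), THF, −78 °C; then MeI, −78 °C to −40 °C
Reagents that add atoms: iodomethane, CI
Why: In this second enolate alkylation methyl iodide should again enter anti to the 4-isobutyl group, which fixes the quaternary carbon with methyl trans and the side chain cis to isobutyl (the C-4 descriptor changes only because the CIP priorities change).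

**Step 7**
Reactants: 14 (3S,4S)-5,7-dimethoxy-3-methyl-3-[3-(2-methyl-1,3-dioxolan-2-yl)propyl]-4-(2-methylpropyl)-3,4-dihydro-2H-chromen-2-one
Product: 15 (3S,4S)-5,7-dimethoxy-3-methyl-3-[3-(2-methyl-1,3-dioxolan-2-yl)propyl]-4-(2-methylpropyl)-3,4-dihydro-2H-chromen-2-ol (both C-2 epimers)
Conditions: i-Bu2AlH (1.1 equiv), CH2Cl2, −78 °C; then H2O
Reagents that add atoms: none
Why: Partial reduction of the aryl lactone should stop at the lactol because the aluminium hemiacetal is stable at −78 °C, and the ketal and methyl ethers are inert.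

**Step 8**
Reactants: 15 (3S,4S)-5,7-dimethoxy-3-methyl-3-[3-(2-methyl-1,3-dioxolan-2-yl)propyl]-4-(2-methylpropyl)-3,4-dihydro-2H-chromen-2-ol
Product: 18 1-[(3aS,9R,9aS)-6,8-dimethoxy-9a-methyl-9-(2-methylpropyl)-1,2,3,3a,9,9a-hexahydrocyclopenta[b]chromen-3-yl]ethan-1-one (both C-3 epimers), via keto lactol 16 (not isolated), via enone phenol 17 (not isolated)
Conditions: 1 M HCl, THF, 23 °C; then pyrrolidine (0.3 equiv), AcOH (0.3 equiv), toluene, 60 °C
Reagents that add atoms: water, O
Why: Ketal hydrolysis and amine-mediated intramolecular aldol condensation of the 6-oxoheptanal unit should give the 1-acetylcyclopentene (five-membered ring preferred over the seven-membered alternative through the methyl group), and 6-exo-trig oxa-Michael addition of the phenol, which can only reach the alkene face carrying the benzylic carbon, should close ring B cis (3a-H cis to 9a-CH3) while C-3 stays epimerisable.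

**Step 9**
Reactants: 18 1-[(3aS,9R,9aS)-6,8-dimethoxy-9a-methyl-9-(2-methylpropyl)-1,2,3,3a,9,9a-hexahydrocyclopenta[b]chromen-3-yl]ethan-1-one; 7 (1Z)-3-bromo-1-iodo-2-(propan-2-yl)prop-1-ene
Product: 20 (4E)-5-iodo-1-[(3aS,9R,9aS)-6,8-dimethoxy-9a-methyl-9-(2-methylpropyl)-1,2,3,3a,9,9a-hexahydrocyclopenta[b]chromen-3-yl]-4-(propan-2-yl)pent-4-en-1-one (both C-3 epimers), via lithium enolate 19 (not isolated)
Conditions: LiN(i-Pr)2 (1.05 equiv), THF, −78 °C; then 7, −78 °C to −40 °C
Reagents that add atoms: none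
Why: Kinetic deprotonation of the methyl ketone at CH3 and SN2 alkylation by the allylic bromide should extend the chain with the alkenyl iodide geometry intact (iodine cis to the chain), and this enolate cannot expel the aryloxide, which is β only to the ring α-carbon.

**Step 10**
Reactants: 20 (4E)-5-iodo-1-[(3aS,9R,9aS)-6,8-dimethoxy-9a-methyl-9-(2-methylpropyl)-1,2,3,3a,9,9a-hexahydrocyclopenta[b]chromen-3-yl]-4-(propan-2-yl)pent-4-en-1-one
Product: 22 (1R,3a′R,9′R,9a′S)-6′,8′-dimethoxy-9a′-methyl-9′-(2-methylpropyl)-5-(propan-2-yl)-1′,2′,9′,9a′-tetrahydro-3a′H-spiro[cyclohexane-1,3′-cyclopenta[b]chromen]-5-en-2-one, via potassium enolate 21 (not isolated)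
Conditions: Pd(PPh3)4 (10 mol %), KOPh (1.5 equiv), THF, 65 °C
Reagents that add atoms: none
Why: Oxidative addition of zerovalent palladium to the alkenyl iodide (geometry retained), exchange of iodide for enolate 21 and C–C reductive elimination from the C-bound palladium enolate should form the bond between the ring-C α-carbon and the vinylic CH; this is the palladium-catalysed intramolecular α-alkenylation of a ketone with an alkenyl halide under KOPh, a known reaction type that tolerates base-sensitive ketones. Ring D closes by reductive elimination from a seven-membered palladacycle, formally a 6-(enolendo)-exo closure, and its double bond stays endocyclic because iodine is cis to the tether. The only new stereocentre, the quaternary spiro carbon, is controlled by the cis-fused B/C bicycle: ring B and its aryl group fold under the concave face of the cyclopentane, so palladium and then the alkenyl carbon are delivered to the convex face, cis to 3a-H and the 9a-methyl group. The step is stereoconvergent and dynamic, because both C-3 epimers of 20, and any material whose ring B opens by retro-oxa-Michael reaction and closes again (only cis is possible), pass through the same planar enolate. The selectivities needed are alkenylation at the tertiary α-carbon rather than the α′-CH2 (only the former gives a six-membered ring, the latter a cyclobutanone) and C- rather than O-alkenylation (favoured by palladium and by the ring size).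

**Step 11**
Reactants: 22 (1R,3a′R,9′R,9a′S)-6′,8′-dimethoxy-9a′-methyl-9′-(2-methylpropyl)-5-(propan-2-yl)-1′,2′,9′,9a′-tetrahydro-3a′H-spiro[cyclohexane-1,3′-cyclopenta[b]chromen]-5-en-2-one
Product: 23 (1S,3a′R,9′R,9a′S)-6′,8′-dimethoxy-9a′-methyl-6-methylidene-9′-(2-methylpropyl)-3-(propan-2-yl)-1′,2′,9′,9a′-tetrahydro-3a′H-spiro[cyclohex-2-ene-1,3′-cyclopenta[b]chromene]
Conditions: Ph3PCH3Br, KOt-Bu, toluene, 80 °C
Reagents that add atoms: methyltriphenylphosphonium bromide, C[P+](c1ccccc1)(c1ccccc1)c1ccccc1.[Br-]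
Why: Wittig methylenation of the hindered ketone at elevated temperature should install the last carbon, and since the α-carbon is quaternary neither epimerisation nor conjugation of the β,γ-double bond is possible.

**Step 12**
Reactants: 23 (1S,3a′R,9′R,9a′S)-6′,8′-dimethoxy-9a′-methyl-6-methylidene-9′-(2-methylpropyl)-3-(propan-2-yl)-1′,2′,9′,9a′-tetrahydro-3a′H-spiro[cyclohex-2-ene-1,3′-cyclopenta[b]chromene]
Product: 24 (1R,6R,3a′R,9′R,9a′S)-6′,8′-dimethoxy-6,9a′-dimethyl-9′-(2-methylpropyl)-3-(propan-2-yl)-1′,2′,9′,9a′-tetrahydro-3a′H-spiro[cyclohex-2-ene-1,3′-cyclopenta[b]chromene]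
Conditions: H2 (5 atm), RhCl(PPh3)3 (10 mol %), benzene/EtOH, 40 °C
Reagents that add atoms: none
Why: Homogeneous hydrogenation with RhCl(PPh3)3 should reduce only the 1,1-disubstituted exocyclic alkene, and because allylic 1,3-strain turns the bulkier O-bearing fusion carbon C-3a′ perpendicular to the methylidene plane, hydrogen should be delivered from the opposite (C-2′) face so that the new methyl group ends up cis to C-3a′ (6R).

**Step 13**
Reactants: 24 (1R,6R,3a′R,9′R,9a′S)-6′,8′-dimethoxy-6,9a′-dimethyl-9′-(2-methylpropyl)-3-(propan-2-yl)-1′,2′,9′,9a′-tetrahydro-3a′H-spiro[cyclohex-2-ene-1,3′-cyclopenta[b]chromene]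
Product: 25 (1R,6R,3a′R,9′R,9a′S)-6′,8′-dimethoxy-6,9a′-dimethyl-9′-(2-methylpropyl)-3-(propan-2-yl)-1′,2′,9′,9a′-tetrahydro-3a′H-spiro[cyclohex-2-ene-1,3′-cyclopenta[b]chromene]-5′,7′-dicarbaldehyde
Conditions: Cl2CHOMe (6 equiv), TiCl4 (6 equiv), CH2Cl2, −78 °C to 0 °C; then H2O
Reagents that add atoms: dichloromethyl methyl ether, COC(Cl)Cl; water, O
Why: Rieche formylation should occur twice because each free position of the trioxygenated ring A is ortho or para to all three oxygen donors, and hydrolysis of the α-chloro ethers releases the two aldehydes.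

**Step 14**
Reactants: 25 (1R,6R,3a′R,9′R,9a′S)-6′,8′-dimethoxy-6,9a′-dimethyl-9′-(2-methylpropyl)-3-(propan-2-yl)-1′,2′,9′,9a′-tetrahydro-3a′H-spiro[cyclohex-2-ene-1,3′-cyclopenta[b]chromene]-5′,7′-dicarbaldehyde
Product: 26 (1R,6R,3a′R,9′R,9a′S)-6′,8′-dihydroxy-6,9a′-dimethyl-9′-(2-methylpropyl)-3-(propan-2-yl)-1′,2′,9′,9a′-tetrahydro-3a′H-spiro[cyclohex-2-ene-1,3′-cyclopenta[b]chromene]-5′,7′-dicarbaldehyde (the target)
Conditions: BCl3 (4 equiv), CH2Cl2, −78 °C to 0 °C; then H2O
Reagents that add atoms: none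
Why: Chelation-assisted cleavage of aryl methyl ethers ortho to a formyl group by BCl3 should remove both methyl groups (each methoxy has a formyl neighbour) at a temperature that spares the ring-D alkene and the secondary alkyl aryl ether of ring B.

**Compound list**

1 | 2-(3-chloropropyl)-2-methyl-1,3-dioxolane | CC1(CCCCl)OCCO1 | starting material
2 | 2-(3-iodopropyl)-2-methyl-1,3-dioxolane | CC1(CCCI)OCCO1 | intermediate
3 | prop-2-yn-1-ol | C#CCO | starting material
4 | isopropylmagnesium chloride | CC(C)[Mg]Cl | starting material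
5 | chloromagnesium (2Z)-3-(chloromagnesio)-2-(propan-2-yl)prop-2-en-1-olate | Cl[Mg]/C=C(\CO[Mg]Cl)C(C)C | intermediate
6 | (2Z)-3-iodo-2-(propan-2-yl)prop-2-en-1-ol | I/C=C(\CO)C(C)C | intermediate
7 | (1Z)-3-bromo-1-iodo-2-(propan-2-yl)prop-1-ene | I/C=C(\CBr)C(C)C | intermediate
8 | 5,7-dimethoxy-2H-chromen-2-one (5,7-dimethoxycoumarin) | O=C1C=Cc2c(OC)cc(OC)cc2O1 | starting material
9 | isobutylmagnesium bromide | CC(C)C[Mg]Br | starting material
10 | (4R)-5,7-dimethoxy-4-(2-methylpropyl)-3,4-dihydro-2H-chromen-2-one | CC(C)C[C@H]1c2c(OC)cc(OC)cc2OC(=O)C1 | intermediate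
11 | lithium enolate of 10, lithium (4R)-5,7-dimethoxy-4-(2-methylpropyl)-4H-chromen-2-olate | CC(C)C[C@H]1c2c(OC)cc(OC)cc2OC([O-])=C1.[Li+] | intermediate
12 | (3R,4R)-5,7-dimethoxy-3-[3-(2-methyl-1,3-dioxolan-2-yl)propyl]-4-(2-methylpropyl)-3,4-dihydro-2H-chromen-2-one (3,4-trans) | CC(C)C[C@H]1c2c(OC)cc(OC)cc2OC(=O)[C@@H]1CCCC1(C)OCCO1 | intermediate
13 | lithium enolate of 12 (2-olate, C-4 arrangement unchanged) | CC(C)C[C@H]1c2c(OC)cc(OC)cc2OC([O-])=C1CCCC1(C)OCCO1.[Li+] | intermediate
14 | (3S,4S)-5,7-dimethoxy-3-methyl-3-[3-(2-methyl-1,3-dioxolan-2-yl)propyl]-4-(2-methylpropyl)-3,4-dihydro-2H-chromen-2-one (methyl trans to isobutyl) | CC(C)C[C@H]1c2c(OC)cc(OC)cc2OC(=O)[C@@]1(C)CCCC1(C)OCCO1 | intermediate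
15 | (3S,4S)-5,7-dimethoxy-3-methyl-3-[3-(2-methyl-1,3-dioxolan-2-yl)propyl]-4-(2-methylpropyl)-3,4-dihydro-2H-chromen-2-ol (both C-2 epimers) | CC(C)C[C@H]1c2c(OC)cc(OC)cc2OC(O)[C@@]1(C)CCCC1(C)OCCO1 | intermediate
16 | 5-[(3S,4S)-2-hydroxy-5,7-dimethoxy-3-methyl-4-(2-methylpropyl)-3,4-dihydro-2H-chromen-3-yl]pentan-2-one | CC(C)C[C@H]1c2c(OC)cc(OC)cc2OC(O)[C@@]1(C)CCCC(C)=O | intermediate
17 | 1-{(3R)-3-[(1R)-1-(2-hydroxy-4,6-dimethoxyphenyl)-3-methylbutyl]-3-methylcyclopent-1-en-1-yl}ethan-1-one | CC(C)C[C@@H](c1c(OC)cc(OC)cc1O)[C@]1(C)CCC(C(C)=O)=C1 | intermediate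
18 | 1-[(3aS,9R,9aS)-6,8-dimethoxy-9a-methyl-9-(2-methylpropyl)-1,2,3,3a,9,9a-hexahydrocyclopenta[b]chromen-3-yl]ethan-1-one (cis-fused, both C-3 epimers) | CC(C)C[C@H]1c2c(OC)cc(OC)cc2O[C@@H]2[C@@]1(C)CCC2C(C)=O | intermediate
19 | lithium enolate of 18 on the methyl side, lithium 1-[(3aS,9R,9aS)-6,8-dimethoxy-9a-methyl-9-(2-methylpropyl)-1,2,3,3a,9,9a-hexahydrocyclopenta[b]chromen-3-yl]ethen-1-olate | CC(C)C[C@H]1c2c(OC)cc(OC)cc2O[C@@H]2[C@@]1(C)CCC2C([O-])=C.[Li+] | intermediate
20 | (4E)-5-iodo-1-[(3aS,9R,9aS)-6,8-dimethoxy-9a-methyl-9-(2-methylpropyl)-1,2,3,3a,9,9a-hexahydrocyclopenta[b]chromen-3-yl]-4-(propan-2-yl)pent-4-en-1-one (both C-3 epimers, iodine cis to the chain CH2) | CC(C)C[C@H]1c2c(OC)cc(OC)cc2O[C@@H]2[C@@]1(C)CCC2C(=O)CC/C(=C\I)C(C)C | intermediate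
21 | potassium enolate of 20 at C-3 (exocyclic C=C to the carbonyl carbon) | CC(C)C[C@H]1c2c(OC)cc(OC)cc2O[C@@H]2[C@@]1(C)CCC2=C([O-])CC/C(=C\I)C(C)C.[K+] | intermediate
22 | (1R,3a′R,9′R,9a′S)-6′,8′-dimethoxy-9a′-methyl-9′-(2-methylpropyl)-5-(propan-2-yl)-1′,2′,9′,9a′-tetrahydro-3a′H-spiro[cyclohexane-1,3′-cyclopenta[b]chromen]-5-en-2-one | CC(C)C[C@H]1c2c(OC)cc(OC)cc2O[C@@H]2[C@@]1(C)CC[C@@]21C=C(C(C)C)CCC1=O | intermediate
23 | (1S,3a′R,9′R,9a′S)-6′,8′-dimethoxy-9a′-methyl-6-methylidene-9′-(2-methylpropyl)-3-(propan-2-yl)-1′,2′,9′,9a′-tetrahydro-3a′H-spiro[cyclohex-2-ene-1,3′-cyclopenta[b]chromene] | CC(C)C[C@H]1c2c(OC)cc(OC)cc2O[C@@H]2[C@@]1(C)CC[C@@]21C=C(C(C)C)CCC1=C | intermediate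
24 | (1R,6R,3a′R,9′R,9a′S)-6′,8′-dimethoxy-6,9a′-dimethyl-9′-(2-methylpropyl)-3-(propan-2-yl)-1′,2′,9′,9a′-tetrahydro-3a′H-spiro[cyclohex-2-ene-1,3′-cyclopenta[b]chromene] | CC(C)C[C@H]1c2c(OC)cc(OC)cc2O[C@@H]2[C@@]1(C)CC[C@@]21C=C(C(C)C)CC[C@H]1C | intermediate
25 | (1R,6R,3a′R,9′R,9a′S)-6′,8′-dimethoxy-6,9a′-dimethyl-9′-(2-methylpropyl)-3-(propan-2-yl)-1′,2′,9′,9a′-tetrahydro-3a′H-spiro[cyclohex-2-ene-1,3′-cyclopenta[b]chromene]-5′,7′-dicarbaldehyde | CC(C)C[C@H]1c2c(OC)c(C=O)c(OC)c(C=O)c2O[C@@H]2[C@@]1(C)CC[C@@]21C=C(C(C)C)CC[C@H]1C | intermediate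
26 | (1R,6R,3a′R,9′R,9a′S)-6′,8′-dihydroxy-6,9a′-dimethyl-9′-(2-methylpropyl)-3-(propan-2-yl)-1′,2′,9′,9a′-tetrahydro-3a′H-spiro[cyclohex-2-ene-1,3′-cyclopenta[b]chromene]-5′,7′-dicarbaldehyde (CNP0121396.1) | CC(C)C[C@H]1c2c(O)c(C=O)c(O)c(C=O)c2O[C@@H]2[C@@]1(C)CC[C@@]21C=C(C(C)C)CC[C@H]1C | target

**Step count and risks**

Total step count: 14. Longest linear sequence: 11 steps (steps 4 to 14, from 8).

Steps most likely to fail:

Step 10. The alkenylpalladium species may be diverted: it could lose iodine by protodehalogenation, or insert syn into the enone that forms when ring B opens by retro-oxa-Michael reaction, which gives a palladium alkyl that cannot turn over. Attack on the concave face would give the wrong spiro epimer. The fallback closes ring D through the same bond by aldol chemistry and sets out from 18. α-Methylenation of the acetyl group (paraformaldehyde, diisopropylammonium trifluoroacetate, THF, reflux) should give the vinyl ketone 1-[(3aS,9R,9aS)-6,8-dimethoxy-9a-methyl-9-(2-methylpropyl)-1,2,3,3a,9,9a-hexahydrocyclopenta[b]chromen-3-yl]prop-2-en-1-one F1. Amine-catalysed Michael addition of 3-methylbutanal should give the keto aldehyde 5-[(3aS,9R,9aS)-6,8-dimethoxy-9a-methyl-9-(2-methylpropyl)-1,2,3,3a,9,9a-hexahydrocyclopenta[b]chromen-3-yl]-5-oxo-2-(propan-2-yl)pentanal F2. Base (DBU, THF) should then bring about intramolecular aldol addition of the ring-C α-carbon, from the convex face, to the aldehyde and give the spiro ketol 6-hydroxy-6′,8′-dimethoxy-9a′-methyl-9′-(2-methylpropyl)-5-(propan-2-yl)-1′,2′,9′,9a′-tetrahydro-3a′H-spiro[cyclohexane-1,3′-cyclopenta[b]chromen]-2-one F3, equilibrating to the isomer with hydroxyl trans to isopropyl. Syn-dehydration with Burgess reagent toward the only carbon that carries a β-hydrogen comes back to the route at 22.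

Step 4. Conjugate addition to the electron-rich coumarin with its peri methoxy group may be sluggish, may give way to 1,2-addition, or may show poor enantioface discrimination. The fallback does not use 8 and 9 but sets out from commercial 3,5-dimethoxyphenol and (E)-5-methylhex-2-enal. Iminium-catalysed Friedel–Crafts alkylation ortho to the phenol with hemiacetal closure (diphenylprolinol trimethylsilyl ether of the hand that leads to 4R, PhCO2H, toluene) should give the lactol (4R)-5,7-dimethoxy-4-(2-methylpropyl)-3,4-dihydro-2H-chromen-2-ol F4. Oxidation (TEMPO, PhI(OAc)2, CH2Cl2) comes back to the route at 10.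

Step 13. TiCl4 and the HCl released may ionise or hydrochlorinate the ring-D alkene, and the second formylation may stop short. The fallback sets out from 24 and replaces electrophilic formylation by halogen–lithium exchange. N-Bromosuccinimide (2.1 equiv, MeCN, 0 °C) should brominate both free ring-A positions to give the dibromide (1R,6R,3a′R,9′R,9a′S)-5′,7′-dibromo-6′,8′-dimethoxy-6,9a′-dimethyl-9′-(2-methylpropyl)-3-(propan-2-yl)-1′,2′,9′,9a′-tetrahydro-3a′H-spiro[cyclohex-2-ene-1,3′-cyclopenta[b]chromene] F5. Twofold bromine–lithium exchange (t-BuLi, THF, −78 °C) and quenching with DMF comes back to the route at 25.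

**Further compounds**

F1 | step 10 | 1-[(3aS,9R,9aS)-6,8-dimethoxy-9a-methyl-9-(2-methylpropyl)-1,2,3,3a,9,9a-hexahydrocyclopenta[b]chromen-3-yl]prop-2-en-1-one | CC(C)C[C@H]1c2c(OC)cc(OC)cc2O[C@@H]2[C@@]1(C)CCC2C(=O)C=C
F2 | step 10 | 5-[(3aS,9R,9aS)-6,8-dimethoxy-9a-methyl-9-(2-methylpropyl)-1,2,3,3a,9,9a-hexahydrocyclopenta[b]chromen-3-yl]-5-oxo-2-(propan-2-yl)pentanal | CC(C)C[C@H]1c2c(OC)cc(OC)cc2O[C@@H]2[C@@]1(C)CCC2C(=O)CCC(C=O)C(C)C
F3 | step 10 | 6-hydroxy-6′,8′-dimethoxy-9a′-methyl-9′-(2-methylpropyl)-5-(propan-2-yl)-1′,2′,9′,9a′-tetrahydro-3a′H-spiro[cyclohexane-1,3′-cyclopenta[b]chromen]-2-one (spiro and ring B/C centres as in 22) | CC(C)C[C@H]1c2c(OC)cc(OC)cc2O[C@@H]2[C@@]1(C)CC[C@@]21C(O)C(C(C)C)CCC1=O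
F4 | step 4 | (4R)-5,7-dimethoxy-4-(2-methylpropyl)-3,4-dihydro-2H-chromen-2-ol | CC(C)C[C@H]1c2c(OC)cc(OC)cc2OC(O)C1
F5 | step 13 | (1R,6R,3a′R,9′R,9a′S)-5′,7′-dibromo-6′,8′-dimethoxy-6,9a′-dimethyl-9′-(2-methylpropyl)-3-(propan-2-yl)-1′,2′,9′,9a′-tetrahydro-3a′H-spiro[cyclohex-2-ene-1,3′-cyclopenta[b]chromene] | CC(C)C[C@H]1c2c(OC)c(Br)c(OC)c(Br)c2O[C@@H]2[C@@]1(C)CC[C@@]21C=C(C(C)C)CC[C@H]1C
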